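**Assumptions (one line each):** Compounds 1 and 5 are commercial (5 can be made from 4-TMS-3-butyn-1-ol by an Appel iodination). The enantiomer of each organocatalyst is the one that gives the drawn configuration. The RCM in Step 15 is assumed to give the (E)-trisubstituted alkene.

## Retrosynthetic overview
1. The 14-membered carbocycle is closed last by RCM at the C4=C5 alkene, joining an isopropenyl carbinol to a terminal vinyl group. The TIPS ether is then removed.
2. The skipped (E,E)-diene arm is built by Zr-catalysed carboalumination/Cu-allylation of a terminal alkyne. This follows the 7-membered α-methylene lactone, which comes from a malonate by decarboxylative methylenation.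
3. The bridged ε-lactone is the first ring formed. A Shi epoxide (S,S) opens at the tertiary carbon with inversion, through 7-exo attack by a malonate tert-butyl ester or acid, to set C12 and C11.
4. C1 is set by an iminium-catalysed malonate Michael addition to an enal. C3 is set by CBS reduction.
5. The building blocks are hex-5-en-1-yne, a TMS-butynyl iodide, acrolein, di-tert-butyl malonate, isopropenylMgBr and allyl bromide. The lactone forms first and the macrocycle last.

## Route

**Step 1**
Reactants: 1 hex-5-en-1-yne
Product: 4 (E)-1-iodo-2-methylhexa-1,5-diene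
Conditions: Me3Al (2), Cp2ZrCl2, CH2Cl2, 23 °C; then I2 (3), THF, –30 → 0 °C
Reagents that add atoms: trimethylaluminium (2) C[Al](C)C; iodine (3) II
Why: Negishi Zr-catalysed methylalumination is a syn addition, so I ends up cis to Me and the E-trisubstituted alkene is fixed. The terminal alkene is untouched.

**Step 2**
Reactants: 4; 5 (4-iodobut-1-yn-1-yl)trimethylsilane
Product: 6 trimethyl[(5E)-6-methyldeca-5,9-dien-1-yn-1-yl]silane
Conditions: 5, Zn dust, LiCl, THF, to give the alkylzinc; then 4, Pd(dppf)Cl2 (5 mol%), THF, 40 °C
Reagents that add atoms: none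
Why: Negishi sp2–sp3 coupling proceeds with retention of alkene geometry, which gives the alkene with Me cis to the new CH2 (E).

**Step 3**
Reactants: 6; 7 Oxone
Product: 8 trimethyl{4-[(2S,3S)-3-(but-3-en-1-yl)-3-methyloxiran-2-yl]but-1-yn-1-yl}silane
Conditions: ent-Shi fructose-derived ketone (30 mol%, L-sorbose series), 7, K2CO3, Bu4NHSO4, MeCN/DMM/aq. Na2B4O7–EDTA, 0 °C
Reagents that add atoms: Oxone (7) [K+].OOS(=O)(=O)[O-] (one O atom)
Why: Shi dioxirane epoxidation of the only trisubstituted alkene, through a spiro transition state, sets C11 and C12 as the (S,S) trans-epoxide. The terminal vinyl group and the TMS-alkyne are inert.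

**Step 4**
Reactants: 8; 9 acrolein
Product: 10 (2E)-5-[(2S,3S)-2-methyl-3-(4-TMS-but-3-yn-1-yl)oxiran-2-yl]pent-2-enal
Conditions: 9 (10 equiv), Hoveyda–Grubbs II (5 mol%), CH2Cl2, 40 °C
Reagents that add atoms: none
Why: Cross-metathesis of a monosubstituted alkene with acrolein gives the (E)-enal (the iminium substrate); the epoxide and alkyne are tolerated.

**Step 5**
Reactants: 10; 11 di-tert-butyl malonate
Product: 12 di-tert-butyl 2-[(1R)-3-oxo-1-{2-[(2S,3S)-2-methyl-3-(4-TMS-but-3-yn-1-yl)oxiran-2-yl]ethyl}propyl]malonate
Conditions: (S)-diphenylprolinol TMS ether (10 mol%), toluene, 0 → 23 °C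
Reagents that add atoms: none
Why: Iminium-catalysed (Jørgensen–Hayashi) conjugate addition, in which the bulky catalyst group blocks one enal face, sets C1 (R).

**Step 6**
Reactants: 12; 13 isopropenylmagnesium bromide
Product: 14 allylic alcohol, C3 epimer mixture
Conditions: 13 (3 equiv), THF, –78 → 0 °C
Reagents that add atoms: none
Why: 1,2-Grignard addition to the aldehyde (the excess equivalents deprotonate the malonate CH); C3 is left for reagent control in Steps 7–8.

**Step 7**
Reactants: 14
Product: 15 isopropenyl ketone
Conditions: Dess–Martin periodinane, NaHCO3, CH2Cl2, 23 °C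
Reagents that add atoms: none
Why: Oxidation removes the C3 stereocentre so that it can be set by catalyst control.

**Step 8**
Reactants: 15
Product: 16 (3S)-alcohol
Conditions: (R)-Me-CBS (20 mol%), catecholborane, toluene, –78 °C
Reagents that add atoms: none
Why: CBS reduction with the isopropenyl group as the large ketone substituent sets C3 (S) by catalyst control.

**Step 9**
Reactants: 16; 17 TIPSCl
Product: 18 TIPS ether
Conditions: 17, imidazole, DMAP, DMF, 50 °C
Reagents that add atoms: triisopropylsilyl chloride (17) CC(C)[Si](Cl)(C(C)C)C(C)C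
Why: Protecting C3–OH stops ionisation and epoxide participation in the acid step; the non-Lewis-acidic silylation spares the epoxide.

**Step 10**
Reactants: 18
Product: 19 bridged α-carboxy-ε-lactone (C12 R, C11 S, C1 R, C3 S)
Conditions: TFA (10 equiv), CH2Cl2, 0 → 23 °C, 3 h; concentrate and azeotrope with toluene
Reagents that add atoms: none
Why: Proposed new method: TFA protonates the trisubstituted epoxide and cleaves the tert-butyl esters, and the ester carbonyl or acid attacks the tertiary epoxide carbon 7-exo-tet with inversion (isobutylene lost), forming the bridged ε-lactone and the C11 alcohol. The closest known reactions are 5/6-exo epoxy-acid lactonisation and tert-butyl carbonate/ester participation in epoxide opening.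

**Step 11**
Reactants: 19; 20 formaldehyde
Product: 21 α-methylene lactone
Conditions: (CH2O)n, piperidine (0.2 equiv), AcOH, pyridine, 60 °C
Reagents that add atoms: none
Why: Decarboxylative Mannich–elimination of the malonic half-ester (Knoevenagel–Doebner type) gives the exocyclic methylene under near-neutral conditions, with no strong base.

**Step 12**
Reactants: 21; 22 acetic anhydride
Product: 23 C11 acetate
Conditions: 22, pyridine, DMAP (cat.), CH2Cl2, 23 °C
Reagents that add atoms: none
Why: Simple acetylation of the hindered secondary alcohol installs the target 11-OAc before later steps.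

**Step 13**
Reactants: 23
Product: 24 terminal alkyne
Conditions: AgNO3 (0.2 equiv), acetone/H2O, 23 °C
Reagents that add atoms: none
Why: Silver-catalysed desilylation is mild and leaves the acetate, the acrylate and the TIPS ether intact.

**Step 14**
Reactants: 24; 25 allyl bromide
Product: 26 skipped (E)-diene with a terminal vinyl group
Conditions: 2, Cp2ZrCl2, ClCH2CH2Cl, 23 °C; then CuCl, 25, THF, 0 °C
Reagents that add atoms: trimethylaluminium (2) C[Al](C)C
Why: Carboalumination gives the E-alkenylalane (Me cis to Al), and Cu-catalysed SN2 allylation with retention builds the C7=C8 E-alkene and the C6–C5 bond.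

**Step 15**
Reactants: 26
Product: 27 macrocyclic TIPS ether
Conditions: Hoveda–Grubbs II (15 mol%), 1,4-benzoquinone (10 mol%), toluene (1 mM), 80 °C
Reagents that add atoms: none
Why: Macro-RCM between the isopropenyl and vinyl termini releases ethylene and closes the 14-membered ring, giving the thermodynamically preferred (E)-trisubstituted alkene.

**Step 16**
Reactants: 27
Product: 28 target
Conditions: HF·pyridine, pyridine, THF, 35 °C
Reagents that add atoms: none
Why: Fluoride removal of the TIPS ether releases the free C3 allylic alcohol without affecting the acetate or alkenes.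

## Compound list
1 | hex-5-en-1-yne | C#CCCC=C | starting material
2 | trimethylaluminium | C[Al](C)C | starting material
3 | iodine | II | starting material
4 | (E)-1-iodo-2-methylhexa-1,5-diene | I/C=C(\C)CCC=C | intermediate
5 | (4-iodobut-1-yn-1-yl)trimethylsilane | ICCC#C[Si](C)(C)C | starting material
6 | trimethyl[(5E)-6-methyldeca-5,9-dien-1-yn-1-yl]silane | C=CCC/C(C)=C/CCC#C[Si](C)(C)C | intermediate
7 | Oxone (KHSO5) | [K+].OOS(=O)(=O)[O-] | starting material
8 | (2S,3S)-epoxide | C=CCC[C@]1(C)O[C@H]1CCC#C[Si](C)(C)C | intermediate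
9 | acrolein | C=CC=O | starting material
10 | (E)-enal epoxide | O=C/C=C/CC[C@]1(C)O[C@H]1CCC#C[Si](C)(C)C | intermediate
11 | di-tert-butyl malonate | CC(C)(C)OC(=O)CC(=O)OC(C)(C)C | starting material
12 | Michael adduct aldehyde (C1 R) | O=CC[C@H](C(C(=O)OC(C)(C)C)C(=O)OC(C)(C)C)CC[C@]1(C)O[C@H]1CCC#C[Si](C)(C)C | intermediate
13 | isopropenylmagnesium bromide | C=C(C)[Mg]Br | starting material
14 | allylic alcohol (C3 epimers) | C=C(C)C(O)C[C@H](C(C(=O)OC(C)(C)C)C(=O)OC(C)(C)C)CC[C@]1(C)O[C@H]1CCC#C[Si](C)(C)C | intermediate
15 | isopropenyl ketone | C=C(C)C(=O)C[C@H](C(C(=O)OC(C)(C)C)C(=O)OC(C)(C)C)CC[C@]1(C)O[C@H]1CCC#C[Si](C)(C)C | intermediate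
16 | (3S)-alcohol | C=C(C)[C@@H](O)C[C@H](C(C(=O)OC(C)(C)C)C(=O)OC(C)(C)C)CC[C@]1(C)O[C@H]1CCC#C[Si](C)(C)C | intermediate
17 | triisopropylsilyl chloride | CC(C)[Si](Cl)(C(C)C)C(C)C | starting material
18 | TIPS ether | C=C(C)[C@@H](O[Si](C(C)C)(C(C)C)C(C)C)C[C@H](C(C(=O)OC(C)(C)C)C(=O)OC(C)(C)C)CC[C@]1(C)O[C@H]1CCC#C[Si](C)(C)C | intermediate
19 | α-carboxy-ε-lactone | OC(=O)C1C(=O)O[C@](C)(CC[C@@H]1C[C@H](O[Si](C(C)C)(C(C)C)C(C)C)C(C)=C)[C@@H](O)CCC#C[Si](C)(C)C | intermediate
20 | formaldehyde | C=O | starting material
21 | α-methylene lactone | C=C1C(=O)O[C@](C)(CC[C@@H]1C[C@H](O[Si](C(C)C)(C(C)C)C(C)C)C(C)=C)[C@@H](O)CCC#C[Si](C)(C)C | intermediate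
22 | acetic anhydride | CC(=O)OC(C)=O | starting material
23 | acetate | C=C1C(=O)O[C@](C)(CC[C@@H]1C[C@H](O[Si](C(C)C)(C(C)C)C(C)C)C(C)=C)[C@@H](OC(C)=O)CCC#C[Si](C)(C)C | intermediate
24 | terminal alkyne | C=C1C(=O)O[C@](C)(CC[C@@H]1C[C@H](O[Si](C(C)C)(C(C)C)C(C)C)C(C)=C)[C@@H](OC(C)=O)CCC#C | intermediate
25 | allyl bromide | C=CCBr | starting material
26 | RCM precursor | C=C1C(=O)O[C@](C)(CC[C@@H]1C[C@H](O[Si](C(C)C)(C(C)C)C(C)C)C(C)=C)[C@@H](OC(C)=O)CC/C(C)=C/CC=C | intermediate
27 | macrocyclic TIPS ether | C=C1C(=O)O[C@]2(C)CC[C@@H]1C[C@H](O[Si](C(C)C)(C(C)C)C(C)C)/C(C)=C/C/C=C(\C)CC[C@@H]2OC(C)=O | intermediate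
28 | target | C=C1C(=O)O[C@]2(C)CC[C@@H]1C[C@H](O)/C(C)=C/C/C=C(\C)CC[C@@H]2OC(C)=O | target

**Total steps: 16. Longest linear sequence: 16 (from hex-5-en-1-yne).**

## Three steps most likely to fail
1. **Step 10 (proposed new lactonisation).** The 7-exo cyclisation may lose to 6-endo epoxide–alkene/alkyne cyclisation, to ionisation, or to competing 8-endo attack.
   Fallback (known chemistry): open epoxide 18 with aqueous acid (inversion at C12), selectively acetylate the C11 secondary OH, cleave the tert-butyl esters to the acid, and close the lactone on the tertiary alcohol with MNBA/DMAP (Shiina).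
2. **Step 15 (macro-RCM).** The 1,1-disubstituted alkene is a poor partner, and the E/Z ratio and isomerisation of the 1,4-diene are uncertain.
   Fallback: macrocyclise by intramolecular HWE (Masamune–Roush) of an α-methyl-β-ketophosphonate onto the C5 aldehyde, then reduce the macrocyclic enone with CBS to set C3.
3. **Step 14 (carboalumination/allylation on the late-stage lactone).** Me3Al may attack the acrylate, the lactone or the acetate.
   Fallback: carry a ketal-protected methyl ketone chain end from Step 2 instead of the TMS-alkyne, then build the skipped diene after lactonisation by E-selective HWE, DIBAL reduction, allylic phosphate formation and vinylMgBr/CuI SN2 coupling.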